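Take two constants: one for gas passing into solution, one for catalyst consuming what has dissolved. If the rate is proportional to catalyst and to dissolved gas, the steady fill (dissolved gas over saturation) is transfer/(transfer + consumption), and the apparent order in free catalyst equals that fill.

| setting | Sunday's | Friday's | flask |
|---|---|---|---|
| left-handed substrate | 16 mM | 36 mM | 24 mM |
| right-handed substrate | 16 mM | 36 mM | 24 mM |
| gas | 0.95 mM (held) | 0.95 mM (held) | 0.95 mM (held) |
| free catalyst | 48 µM | 48 µM | 48 µM |
| remark | run made earlier | run made earlier |  |

- Sunday's (time / min: left-handed product / %): 1.33: 5.3; 3.00: 13.2; 4.00: 18.0; 6.00: 28.2; 8.00: 38.4; 10.0: 48.0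
- Friday's (time / min: left-handed product / %): 1.33: 2.4; 3.00: 5.7; 4.00: 8.0; 6.00: 12.1; 8.00: 16.7; 10.0: 21.6

(each reading ± 0.3 percentage points)

- apparent order in free catalyst when 20% of the left-handed substrate and right-handed substrate together are converted (percent change of the rate of making left-handed product for one percent more free catalyst charged)

- free catalyst is single-handed; left-handed substrate and right-handed substrate are mirror images of each other, charged as a racemate, each of them at the stated concentration
- the numbers in the tables scatter by 0.3 percentage points (one standard deviation)
- at the start none of the gas is in solution
- no earlier run changes the charge of free catalyst; that part of a forecast is a guess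

By 10.0 min, Sunday's run has made left-handed product at an average 1.54 mM min⁻¹ and Friday's run at an average 1.56 mM min⁻¹, so these two charges give the same rate to within the scatter of the readings. Dividing by saturation gives the least transfer constant, the one that would supply this rate from empty solution:

least transfer constant = rate / saturation = 1.62 min⁻¹

Sunday's first reading trails that line by a lag:

lag = 0.226 min

fill × (1 − fill) = least transfer constant × lag = 0.365

That product exceeds 0.250, the peak of the left side, reached at a fill of 0.5. The lag, one scattered reading, is therefore the weak link. Reforged as short enough to allow a root, it brings my reckoning to that peak, and I commit to an order near 0.5.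

The forecast differs and gives 0.1: “gas transfer is the slow step, with dissolved gas near 7% of saturation”.

The flask gives 0.84.

    free catalyst + left-handed substrate ⇌ catalyst intermediate A (K = 79.0 M⁻¹, k = 86000 M⁻¹ s⁻¹)
    free catalyst + right-handed substrate ⇌ catalyst intermediate B (K = 1200 M⁻¹, k = 3600 M⁻¹ s⁻¹)
    reagent + catalyst intermediate A → free catalyst + left-handed product (k = 8400 M⁻¹ s⁻¹)
    reagent + catalyst intermediate B → free catalyst + right-handed product (k = 920 M⁻¹ s⁻¹)
    gas ⇌ reagent, rate k5*(csat - [reagent]) (kL = 0.400 s⁻¹)

In the flask at 6.00 min, catalyst intermediate B held 85.0% of the catalyst and reagent, the dissolved gas, stood at 0.808 mM, while both product steps ran, with left-handed product at 18.7% and right-handed product at 23.2%. As an estimate for this flask, the least transfer constant from Sunday's run, scaled up by the ratio of both products to left-handed product at that time and set against the transfer constant 24.0 min⁻¹, uses 0.151 of the supply, leaving a fill of 0.849.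

The data are calculated with constants of no real substance; the scatter is artificial.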